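Given time, step 3 brings the ratio of J to Z to 5.9, so the share of Z in the pair heads for 14.5%; the question is how much of that fall each set-up has made at its end or outlet.

    D + G → E + Z (k1 = 0.0819 M⁻¹ s⁻¹)
    D + E → Z + E, rate k2*[E]*[D] (k2 = 1.42 M⁻¹ s⁻¹)
    Z ⇌ J (K3 = 5.9, k3 = 4.32 × 10⁻⁴ s⁻¹)

| flask | D | G | time | remark |
|---|---|---|---|---|
| Saturday's | 0.020 M (fed, over 40.0 min) | 0.50 mM | 40 min | all but D at the start; D goes in evenly over 40.0 min, the run ends at 40 min |
| Sunday's | 0.020 M | 0.50 mM | 40 min | a closed flask charged with all of it at once and left for 40 min |
| Monday's | 0.020 M | 0.50 mM |  | one stirred flow tank at steady state, fed with the mixture as stated, mean residence time 40 min |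

- the stated concentrations are those of everything mixed, before any reaction; amounts are the same in each set-up
- the feed brings no volume worth counting
- run time (Saturday's): 40 min

1. the set-up with the highest share of Z in all that became Z or J, at the outlet or at the end ("none" if the first two lie within 2 percentage points) (Saturday's / Sunday's / Monday's / none)
2. share of Z in all that became Z or J, at the outlet or at the end, Saturday's
3. share of Z in all that became Z or J, at the outlet or at the end, Sunday's
4. share of Z in all that became Z or J, at the outlet or at the end, Monday's

Each G gives one E, and each E turns D over 17.3 times faster than each G does, so step 2, pseudo-first-order in D at a given E, makes most of the Z and step 1 seeds it. But the amount of Z does not enter the share; its age does. Step 3 is first order both ways, so the excess of a parcel's share over 14.5% decays as exp(−rate × age), with the relaxation rate of the pair, forward and back constants added, 0.0303 min⁻¹. Over 40 min that makes a number I call x, 1.21.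

So I average over ages. Monday's tank has exponential ages, which keeps a fraction 1/(1 + x) of the excess and gives 53.1% without needing D. Sunday's flask, with the making taken as even over the run, gives 64.0%. Saturday's D arrives gradually, so I let the making rise in step with time, and that gives 73.8%, the youngest Z of the set-ups.

The forecast gives 78% for Saturday's, 63% for Sunday's and 53.1% for Monday's, above me on Saturday's and below me on Sunday's, holding that “the share depends mainly on how recently the Z was made”.

Saturday's ends at 77.9%, Sunday's at 62.7%, Monday's at 53.1%, so Saturday's leads. In Sunday's flask step 1 has 58% of its turnover done by 8.00 min, while step 2 takes D down to 29.1% by 40.0 min and step 3 brings J up to 26.4%. In Saturday's flask Z and J together reach 5.01% of the D charged by 20.0 min and 36.2% by 40.0 min. Through 0.0303 min⁻¹, these shares read as a single effective age of Z of 9.87 min in Saturday's, 18.9 min in Sunday's, and, from its share of 58.4%, 22.0 min in Sunday's neighbour with 0.080 M of D.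

The constants used here are invented; what happens was integrated by code.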